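The pitfall in these flasks is to read the zeta run as zero, since its starting material sits within scatter of the charge, and then to carry that zero over to flasks with more impurity than catalyst.

| setting | delta | zeta | Friday's | Saturday's | Monday's |
|---|---|---|---|---|---|
| starting material | 0.72 M | 0.72 M | 0.72 M | 0.72 M | 0.72 M |
| reagent | 0.90 equiv | 0.90 equiv | 0.900 equiv | 0.900 equiv | 0.900 equiv |
| free catalyst | 0.2 mol% | 0.2 mol% | 0.2 mol% | 0.2 mol% | 0.2 mol% |
| impurity | 1 mM | 7 mM | 5.0 mM | 0.80 mM | 2.0 mM |
| remark | run made earlier | run made earlier |  |  |  |
| time |  |  | 10 min | 10 min | 10 min |

| run | time / min | open intermediate / % | starting material / % | product / % |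
|---|---|---|---|---|
| delta | 1.00 | 24 | 75 | 6 |
| delta | 2.00 | 31 | 55 | 5 |
| delta | 3.00 | 36 | 53 | 12 |
| delta | 4.00 | 40 | 44 | 11 |
| delta | 5.00 | 37 | 40 | 20 |
| zeta | 1.00 | 1 | 98 | 2 |
| zeta | 2.00 | 5 | 96 | 1 |
| zeta | 3.00 | 2 | 97 | 1 |
| zeta | 4.00 | 5 | 98 | 0 |
| zeta | 5.00 | 2 | 99 | 2 |

(readings scatter by 2 percentage points)

- the numbers in the tables scatter by 2 percentage points (one standard deviation)

- which of these there is most of at the end, counted by the starting material in it, Friday's (open intermediate / product / starting material)
- which of these there is most of at the end, counted by the starting material in it, Saturday's (open intermediate / product / starting material)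
- which of these there is most of at the end, counted by the starting material in it, Monday's (open intermediate / product / starting material)
- amount of the one of these that there is most of at the end, in percent of the starting material charged, Friday's
- amount of the one of these that there is most of at the end, in percent of the starting material charged, Saturday's
- amount of the one of these that there is most of at the end, in percent of the starting material charged, Monday's

I order the run by time scales. First comes the poisoning, as I read it: zeta reads 98% starting material at 1.00 min and 99% at 5.00 min, so whatever stopped it was over within the first minute. Next comes the opening of starting material, which in delta takes minutes, down to 40% at 5.00 min. Last comes product in delta, with 20% at that time, less than the 37% of open intermediate.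

I assume that impurity consumes free catalyst one to one, and that opening goes with starting material times free catalyst while poisoning goes with impurity times free catalyst. Dividing one rate by the other then removes both free catalyst and time: the logarithm of the fraction of starting material left is a fixed multiple of the logarithm of the fraction of impurity left. That multiple is my toll ratio, a selectivity factor. In zeta the catalyst charge equals 20.6% of the impurity charge, and the mean of 5 readings leaves 97.6% starting material, so the ratio is 0.105, a reading good to about a third.

Raising the impurity left to this power, I expect 96.5% starting material in Friday's and 87.4% in Monday's, whatever the time after the first minutes. Saturday's impurity is 55.6% of its catalyst, so its surviving catalyst runs 1.45 times delta's. Delta's open intermediate reads level late on, so I draw product as a straight line at delta's mean slope times that factor, which gives 52.4% product in Saturday's, more than the other two together.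

The forecast gives starting material at 98.5% for Friday's, product at 46% for Saturday's, lower than mine, and starting material at 98% for Monday's, higher than mine, adding “Monday's is the less certain”.

The flasks end at 96.5% starting material in Friday's, 53.2% product in Saturday's and 87.7% starting material in Monday's. In Monday's, spent catalyst stands at 100% of the catalyst charged, with 28% of the impurity left, and that impurity raised to 0.105 gives 87.5%.

    starting material + free catalyst ⇌ free catalyst + open intermediate (K = 8.90, k = 8.60 L mol⁻¹ s⁻¹)
    free catalyst + open intermediate ⇌ catalyst intermediate (K = 3.10 L mol⁻¹, k = 10.0 L mol⁻¹ s⁻¹)
    reagent + catalyst intermediate → free catalyst + product (k = 8.40 L mol⁻¹ s⁻¹)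
    free catalyst + impurity → spent catalyst (k = 83.0 L mol⁻¹ s⁻¹)

A neighbouring flask is Saturday's with 0.08 mol% of free catalyst, which leaves 28.0% of its impurity by the one-to-one count, so the toll ratio gives 87.4%, and that flask ends at 87.7% starting material.

(The readings are simulated with made-up constants; noise was put on by code.)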